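How much product stands in the flask at 80 min, and with what excess?

in all of them: left-handed substrate 49 mM; right-handed substrate 49 mM; gas 3.1 mM (held)

|  | racemization catalyst | remark | time |
|---|---|---|---|
| zeta | 0.34 mM | run made earlier |  |
| flask | 0.17 mM |  | 80 min |

zeta run (percent of the left-handed substrate and right-handed substrate together charged)

| time / min | left-handed product / % | right-handed product / % | left-handed substrate / % |
|---|---|---|---|
| 6.00 | 8.3 | 3.3 | 41.7 |
| 12.0 | 17.2 | 7.0 | 33.7 |
| 20.0 | 26.0 | 12.1 | 24.9 |
| 25.0 | 30.6 | 14.9 | 20.1 |

(each reading ± 0.3 percentage points)

* left-handed product and right-handed product together, in percent of the left-handed substrate and right-handed substrate charged together, at 80 min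
* excess of left-handed product over right-handed product in the product at 80 min
* whether the exchange between left-handed substrate and right-handed substrate keeps pace with the reaction: how far the product's excess at 80 min gets from its value without exchange to its value with instant exchange (above 80% keeps pace, below 20% hardly takes part, else lags behind)

- reagent is single-handed; left-handed substrate and right-handed substrate are mirror images of each other, charged as a racemate, each of them at the stated concentration
- at the start none of the gas is in solution
- an excess is the difference of the two amounts in percent of their sum
- an excess is below zero if the other one leads
- no earlier run changes the charge of racemization catalyst; that part of a forecast is a guess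
- the handed part of reagent does not stay in what it makes, so the products of the two hands are mirror images too

In the zeta run, the charge reacts at 0.0210 min⁻¹ between 6.00 min and 12.0 min. Between 20.0 min and 25.0 min that rate is multiplied by 0.705. The pseudo-first-order rate of left-handed substrate, however, is multiplied by 1.21. So in the zeta run the rate falls while the rate per amount of left-handed substrate rises.

My reckoning supposes that reagent is used as fast as gas transfer makes it. Its level then falls short of 3.1 mM in step with the product rate, and summing over time gives:

t = a·θ + W·y, with θ = ln(c left-handed substrate at the start / c left-handed substrate now)

The readings at 12.0 min and 25.0 min give a = 14.4 min and W = 26.1 min. W is the supply time: the minutes gas transfer needs to deliver reagent for the whole charge at full drive. Both are uncertain readings. The selectivity factor reads 2.44.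

Two passes at 80 min:

θ = 3.75, y = 88.1%

θ = 3.96, y = 89.2%

Without exchange, my reckoning gives an excess of 9.96%. In the zeta run at 25.0 min, left-handed substrate plus left-handed product reads 0.7 percentage points above half, with a scatter of 0.3 points on each reading, so I expect little exchange.

The forecast, working from “Rate constants from product rate over remaining substrate”, gives 83.6%, below my figure, and 18.4%, above my figure without exchange; on pace it says hardly takes part.

The flask gives 89.3%, 12.8% and hardly takes part, at 6.8% of the way.

    reagent + right-handed substrate → right-handed product (k = 9.00 L mol⁻¹ min⁻¹)
    gas ⇌ reagent, rate k2*(csat - [reagent]) (kL = 1.30 min⁻¹)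
    2 racemization catalyst ⇌ resting dimer (K = 15000 L mol⁻¹, k = 1000 L mol⁻¹ min⁻¹)
    left-handed substrate + racemization catalyst ⇌ right-handed substrate + racemization catalyst, rate k4*[racemization catalyst]*[left-handed substrate] forward; the back reaction follows from the equilibrium constant (k = 26.0 L mol⁻¹ min⁻¹)
    reagent ⇌ dormant form (K = 240, k = 0.0200 min⁻¹)
    reagent + left-handed substrate → left-handed product (k = 23.0 L mol⁻¹ min⁻¹)

In the flask, reagent is made 1.02 times as fast as it is used at 80.0 min, while it climbs from 1.55 mM at 8.00 min to 2.81 mM at 80.0 min. In my reckoning, with W as read from the zeta run, the term W·y comes to 23.3 min of the 80 min.

The neighbour flask with 0.43 mM of racemization catalyst has the same gas, and the rule holds no catalyst term, so W and a give 89.2% there too. Computed, that neighbour reaches 89.5%, with excess 14.2%.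

The readings were computed from invented constants, noise included.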